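The route rests on a formal (3+3) disconnection of ring C (the pyran) at C4–C4a and O1–C2. It exploits the substitution of ring A: with the prenyl group on C8 between O1 and the 7-OH, the ring A precursor 5-methoxy-2-prenylresorcinol is symmetric, its two OH groups (future O1 and 7-OH) and its two free CH positions (future C4a and C6) being equivalent, so union with an aryl vinyl ketone can give one constitution only. In one operation a chiral phosphoric acid mediates Friedel–Crafts conjugate addition (C4–C4a) and hemiketalisation (O1–C2), and a Hantzsch ester reduces the derived oxocarbenium ion enantioselectively at C2. The precursors are the unprotected resorcinol and 1-(3-hydroxy-5-methoxyphenyl)prop-2-en-1-one.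

Key step: step 6

Assumption: one enantiomer of the acid is assumed to direct hydride to the face of the cation that gives (2R); no model secures the sense for the ion pair, and that enantiomer is assigned by a test reaction.

Step 1
Reactants: 1 5-methoxybenzene-1,3-diol
Product: 2 1-methoxy-3,5-bis(methoxymethoxy)benzene
Conditions: NaH (2.5 equiv), MOMCl (2.4 equiv), DMF, 0 °C to rt
Reagents that add atoms: chloromethyl methyl ether (MOMCl), COCCl
Why: Williamson-type O-alkylation of the bis-phenoxide with the hard α-chloro ether should give the bis-acetal, whose two OMOM groups serve as directing groups in step 2.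

Step 2
Reactants: 2 1-methoxy-3,5-bis(methoxymethoxy)benzene
Product: 4 5-methoxy-1,3-bis(methoxymethoxy)-2-(3-methylbut-2-en-1-yl)benzene, via aryllithium 3 (not isolated)
Conditions: n-BuLi (1.15 equiv), THF, 0 °C; then CuI (10 mol%), prenyl bromide (1.3 equiv), −78 °C to rt
Reagents that add atoms: 1-bromo-3-methylbut-2-ene (prenyl bromide), CC(C)=CCBr
Why: Directed ortho-metalation should occur at the carbon between the two OMOM groups (doubly coordinated and most acidic), and copper-assisted alkylation of the aryllithium at the unhindered CH2 of the allylic bromide should give the linear prenyl arene.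

Step 3
Reactants: 4 5-methoxy-1,3-bis(methoxymethoxy)-2-(3-methylbut-2-en-1-yl)benzene
Product: 5 5-methoxy-2-(3-methylbut-2-en-1-yl)benzene-1,3-diol
Conditions: HCl (1.25 M in MeOH), 40 °C
Reagents that add atoms: none
Why: Acid-catalysed transacetalisation to methanol (MOM cleavage) should free both phenols, dilute methanolic HCl being too weak to protonate the trisubstituted alkene at a useful rate.

Step 4
Reactants: 6 3-hydroxy-5-methoxybenzaldehyde
Product: 7 1-(3-hydroxy-5-methoxyphenyl)prop-2-en-1-ol (racemic)
Conditions: CH2=CHMgBr (2.5 equiv), THF, −20 °C to rt; sat. aq NH4Cl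
Reagents that add atoms: vinylmagnesium bromide, C=C[Mg]Br
Why: Grignard 1,2-addition, with the first equivalent consumed by the phenol, should give the allylic alcohol, whose stereocentre is left uncontrolled because step 5 removes it.

Step 5
Reactants: 7 1-(3-hydroxy-5-methoxyphenyl)prop-2-en-1-ol
Product: 8 1-(3-hydroxy-5-methoxyphenyl)prop-2-en-1-one
Conditions: activated MnO2 (15 equiv), CH2Cl2, rt; filtered and used at once as a dilute solution
Reagents that add atoms: none
Why: Heterogeneous MnO2 oxidation is selective for the allylic and benzylic carbinol and should leave the phenol untouched, giving the aryl vinyl ketone.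

Step 6
Reactants: 5 5-methoxy-2-(3-methylbut-2-en-1-yl)benzene-1,3-diol (2.0 equiv); 8 1-(3-hydroxy-5-methoxyphenyl)prop-2-en-1-one
Product: 12 (2R)-2-(3-hydroxy-5-methoxyphenyl)-5-methoxy-8-(3-methylbut-2-en-1-yl)-3,4-dihydro-2H-chromen-7-ol (the target), via open-chain ketone 9 (not isolated), via hemiketal 10 (not isolated), via 4H-chromene enol ether 11 (not isolated)
Conditions: 3,3'-bis(2,4,6-triisopropylphenyl)-1,1'-binaphthalene-2,2'-diyl hydrogen phosphate (10 mol%, used as whichever enantiomer delivers the 2R product), 5 Å MS, ClCH2CH2Cl, rt, slow addition of 8, argon; then diethyl 2,6-dimethyl-1,4-dihydropyridine-3,5-dicarboxylate (Hantzsch ester, 1.4 equiv), 45 °C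
Reagents that add atoms: none
Why: Proposed new method: the phosphoric acid activates enone 8 by hydrogen bonding, the free ring CH of 5 (ortho to OH and OMe, para to the second OH) adds to its CH2 terminus in a Friedel–Crafts conjugate addition (C4–C4a, ketone 9), the adjacent OH adds to the aryl ketone (O1–C2, hemiketal 10), and acid-promoted loss of water gives a 2-aryl-3,4-dihydrochromenylium phosphate ion pair (conjugate acid of enol ether 11) that accepts hydride from the Hantzsch ester at C2. The closest known reaction types are the Brønsted acid-catalysed annulation of phenols and naphthols with vinyl ketones to 2-aryl-4H-chromenes and the chiral phosphate-directed Hantzsch ester reduction of benzopyrylium, isobenzopyrylium and cyclic iminium ions; what is new is their union in one flask and hydride delivery to a ketone-derived, non-aromatic oxocarbenium carbon. Ring C closes by 6-exo-trig attack of the phenol oxygen on the carbonyl carbon. The C2 stereocentre is set under catalyst control in the hydride transfer, the chiral phosphate shielding one face of the planar cation while binding the dihydropyridine N–H. Regioselectivity needs no reagent control because the two OH groups and the two free CH positions of 5 are equivalent and the third nucleophilic carbon carries the prenyl group, whereas single alkylation relies on the excess of 5 and slow addition of 8. Chemoselectivity follows from the reagents: the Hantzsch ester reduces the oxocarbenium ion only, and the weak acid does not protonate the prenyl alkene.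

Compound list
1 | 5-methoxybenzene-1,3-diol | COc1cc(O)cc(O)c1 | starting material
2 | 1-methoxy-3,5-bis(methoxymethoxy)benzene | COCOc1cc(OC)cc(OCOC)c1 | intermediate
3 | [4-methoxy-2,6-bis(methoxymethoxy)phenyl]lithium | [Li]c1c(OCOC)cc(OC)cc1OCOC | intermediate
4 | 5-methoxy-1,3-bis(methoxymethoxy)-2-(3-methylbut-2-en-1-yl)benzene | COCOc1cc(OC)cc(OCOC)c1CC=C(C)C | intermediate
5 | 5-methoxy-2-(3-methylbut-2-en-1-yl)benzene-1,3-diol | COc1cc(O)c(CC=C(C)C)c(O)c1 | intermediate
6 | 3-hydroxy-5-methoxybenzaldehyde | COc1cc(O)cc(C=O)c1 | starting material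
7 | 1-(3-hydroxy-5-methoxyphenyl)prop-2-en-1-ol (racemic) | COc1cc(O)cc(C(O)C=C)c1 | intermediate
8 | 1-(3-hydroxy-5-methoxyphenyl)prop-2-en-1-one | COc1cc(O)cc(C(=O)C=C)c1 | intermediate
9 | 3-[2,4-dihydroxy-6-methoxy-3-(3-methylbut-2-en-1-yl)phenyl]-1-(3-hydroxy-5-methoxyphenyl)propan-1-one | COc1cc(O)cc(C(=O)CCc2c(OC)cc(O)c(CC=C(C)C)c2O)c1 | intermediate
10 | 2-(3-hydroxy-5-methoxyphenyl)-5-methoxy-8-(3-methylbut-2-en-1-yl)-3,4-dihydro-2H-chromene-2,7-diol (racemic, labile hemiketal) | COc1cc(O)cc(C2(O)CCc3c(OC)cc(O)c(CC=C(C)C)c3O2)c1 | intermediate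
11 | 2-(3-hydroxy-5-methoxyphenyl)-5-methoxy-8-(3-methylbut-2-en-1-yl)-4H-chromen-7-ol (enol ether; its C3-protonated form is the oxocarbenium ion that is reduced) | COc1cc(O)cc(C2=CCc3c(OC)cc(O)c(CC=C(C)C)c3O2)c1 | intermediate
12 | (2R)-2-(3-hydroxy-5-methoxyphenyl)-5-methoxy-8-(3-methylbut-2-en-1-yl)-3,4-dihydro-2H-chromen-7-ol | COc1cc(O)cc([C@H]2CCc3c(OC)cc(O)c(CC=C(C)C)c3O2)c1 | target

Total step count: 6. Longest linear sequence: 4 steps (steps 1, 2, 3 and 6).

Steps most likely to fail

1. Step 6 (Proposed new method). The hydride transfer may proceed with poor facial selectivity in a loosely organised ion pair. The hemiketal may ionise too slowly under the weak acid. A second Friedel–Crafts alkylation at C6 may compete. The fallback uses known chemistry, sets out from 5 and 8 and comes back to the route at 12. Conjugate addition of 5 to 8 under an achiral acid (diphenyl hydrogen phosphate, CH2Cl2, rt) is stopped at ketone 9, which is isolated. Noyori asymmetric transfer hydrogenation with RuCl(p-cymene)[(S,S)-TsDPEN] in HCO2H/Et3N should reduce the aryl ketone, with the facial sense known for acetophenone-type ketones, to (1S)-3-[2,4-dihydroxy-6-methoxy-3-(3-methylbut-2-en-1-yl)phenyl]-1-(3-hydroxy-5-methoxyphenyl)propan-1-ol F1. Intramolecular Mitsunobu etherification (PPh3, DIAD, THF, 0 °C) by the flanking phenol should then close ring C with inversion to give (2R)-configured 12. The meta-oxygenated ring B does not stabilise a benzylic cation, so the displacement should stay SN2.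

2. Step 5. The unprotected, electron-poor aryl vinyl ketone may polymerise or oligomerise by phenol oxa-Michael addition on handling. The fallback sets out from 6 and comes back to the route at 9. Silylation (TBSCl, imidazole, DMF) should give 3-[(tert-butyldimethylsilyl)oxy]-5-methoxybenzaldehyde F2. Addition of CH2=CHMgBr should give 1-{3-[(tert-butyldimethylsilyl)oxy]-5-methoxyphenyl}prop-2-en-1-ol F3, and MnO2 oxidation should give 1-{3-[(tert-butyldimethylsilyl)oxy]-5-methoxyphenyl}prop-2-en-1-one F4, which has no free phenol and can be purified. Friedel–Crafts conjugate addition of 5 to F4 (diphenyl hydrogen phosphate, CH2Cl2) should give 1-{3-[(tert-butyldimethylsilyl)oxy]-5-methoxyphenyl}-3-[2,4-dihydroxy-6-methoxy-3-(3-methylbut-2-en-1-yl)phenyl]propan-1-one F5. Bu4NF/AcOH in THF should remove the silyl group to give 9, which is then exposed to the chiral acid and Hantzsch ester stage of step 6.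

3. Step 3. Acid may trigger cyclisation of the prenyl group onto a freed ortho hydroxyl (2,2-dimethylchroman formation) or addition of methanol or HCl across the alkene. The fallback replaces the acid-labile acetals by fluoride-labile ones, sets out from 1 and comes back to the route at 5. NaH and 2-(trimethylsilyl)ethoxymethyl chloride in DMF should give 1-methoxy-3,5-bis{[2-(trimethylsilyl)ethoxy]methoxy}benzene F6. Treatment with n-BuLi in THF at 0 °C should give [4-methoxy-2,6-bis{[2-(trimethylsilyl)ethoxy]methoxy}phenyl]lithium F7, which with CuI (10 mol%) and prenyl bromide should give 5-methoxy-2-(3-methylbut-2-en-1-yl)-1,3-bis{[2-(trimethylsilyl)ethoxy]methoxy}benzene F8. Bu4NF in DMPU at 80 °C should cleave both acetals by fluoride-induced fragmentation under non-acidic conditions to give 5.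

Further compounds
F1 | step 6 | (1S)-3-[2,4-dihydroxy-6-methoxy-3-(3-methylbut-2-en-1-yl)phenyl]-1-(3-hydroxy-5-methoxyphenyl)propan-1-ol | COc1cc(O)cc([C@@H](O)CCc2c(OC)cc(O)c(CC=C(C)C)c2O)c1
F2 | step 5 | 3-[(tert-butyldimethylsilyl)oxy]-5-methoxybenzaldehyde | COc1cc(O[Si](C)(C)C(C)(C)C)cc(C=O)c1
F3 | step 5 | 1-{3-[(tert-butyldimethylsilyl)oxy]-5-methoxyphenyl}prop-2-en-1-ol | COc1cc(O[Si](C)(C)C(C)(C)C)cc(C(O)C=C)c1
F4 | step 5 | 1-{3-[(tert-butyldimethylsilyl)oxy]-5-methoxyphenyl}prop-2-en-1-one | COc1cc(O[Si](C)(C)C(C)(C)C)cc(C(=O)C=C)c1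
F5 | step 5 | 1-{3-[(tert-butyldimethylsilyl)oxy]-5-methoxyphenyl}-3-[2,4-dihydroxy-6-methoxy-3-(3-methylbut-2-en-1-yl)phenyl]propan-1-one | COc1cc(O[Si](C)(C)C(C)(C)C)cc(C(=O)CCc2c(OC)cc(O)c(CC=C(C)C)c2O)c1
F6 | step 3 | 1-methoxy-3,5-bis{[2-(trimethylsilyl)ethoxy]methoxy}benzene | COc1cc(OCOCC[Si](C)(C)C)cc(OCOCC[Si](C)(C)C)c1
F7 | step 3 | [4-methoxy-2,6-bis{[2-(trimethylsilyl)ethoxy]methoxy}phenyl]lithium | [Li]c1c(OCOCC[Si](C)(C)C)cc(OC)cc1OCOCC[Si](C)(C)C
F8 | step 3 | 5-methoxy-2-(3-methylbut-2-en-1-yl)-1,3-bis{[2-(trimethylsilyl)ethoxy]methoxy}benzene | COc1cc(OCOCC[Si](C)(C)C)c(CC=C(C)C)c(OCOCC[Si](C)(C)C)c1
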